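**Retrosynthetic overview**

Numbering: C1 (bridgehead with prenyl, next to C8), C2=O, C3 (aroyl), C4 (enol C–O), C5 (bridgehead with prenyl), C6 (CH2), C7 (CH–prenyl, C1' = first prenyl carbon), C8 (Me, 4-methylpent-3-enyl), C9=O; ring A = C1–C2–C3–C4–C5–C9, ring B = C1–C8–C7–C6–C5–C9.
End game: two O-methyl groups are cleaved last; the C7 prenyl group and the C7 stereocentre come from exo-face hydroboration of a C7=C1' exocyclic alkene and B-alkyl Suzuki–Miyaura coupling.
Key disconnection: ring B is closed last by forming C6–C7, a palladium-catalysed alkyl Heck 6-exo cyclisation of a C5 iodomethyl group onto the C7=C1' vinyl group. It is made possible by two quaternary carbons: C5 (no β-hydrogen at C6, and C6 held 1,3-cis to the C8 arm across C9) and C8 (H7 is the only β-hydrogen after closure, so elimination must give the exocyclic alkene).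
Ring A comes from phloroglucinol: aroyl at C3 and formyl at C5 (the formyl carbon is C6 and deactivates C5), prenyl at C1, then asymmetric dearomatising reverse nerylation at C1 (sets C1 and C8), then dearomatising prenylation at C5 anti to that group (sets C5 with C6 cis to C8), then CHO to CH2I.
Ring order: ring A first (aromatic, dearomatised at C1, then at C5), ring B second.

Key step: step 9

Assumption (step 4): the Z allyl fragment, with whichever ligand antipode delivers C1 as in 9, is taken to give the C8 configuration drawn; if the sense at C8 is opposite, geranyl acetate is used and nothing else changes.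
Assumption (steps 4 to 7): each dearomatised triketone is drawn as one enol tautomer and the methylation of step 7 is drawn on the C4 oxygen; the C2 O-methyl isomer would pass through the same steps to the same target.

**Route**

Step 1
Reactants: 1 phloroglucinol; 2 3-methoxybenzoyl chloride
Product: 3 (3-methoxyphenyl)(2,4,6-trihydroxyphenyl)methanone
Conditions: AlCl3, PhNO2, 60 °C; aq HCl
Reagents that add atoms: none
Why: Friedel–Crafts C-acylation of the electron-rich triol, in which chelation of AlCl3 by the first ketone and its ortho hydroxyl groups should stop the reaction at the mono-ketone and the meta methoxy group should not be cleaved.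

Step 2
Reactants: 3 (3-methoxyphenyl)(2,4,6-trihydroxyphenyl)methanone
Product: 5 2,4,6-trihydroxy-3-(3-methoxybenzoyl)benzaldehyde, via iminium chloride 4 (not isolated)
Conditions: POCl3, DMF, EtOAc, 0 °C to rt; then H2O, 50 °C
Reagents that add atoms: N,N-dimethylformamide, CN(C)C=O; water, O
Why: Vilsmeier–Haack formylation of one of the two equivalent free ring carbons, held at one formyl group by stoichiometry and deactivation, followed by hydrolysis of the iminium salt.

Step 3
Reactants: 5 2,4,6-trihydroxy-3-(3-methoxybenzoyl)benzaldehyde; 6 prenyl bromide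
Product: 7 2,4,6-trihydroxy-3-(3-methoxybenzoyl)-5-(3-methylbut-2-en-1-yl)benzaldehyde
Conditions: 10% aq KOH, 0 °C
Reagents that add atoms: none
Why: C-alkylation of the phloroglucinol anion by the soft allylic bromide in a protic medium, which can only take place at the single unsubstituted ring carbon (C1).

Step 4
Reactants: 7 2,4,6-trihydroxy-3-(3-methoxybenzoyl)-5-(3-methylbut-2-en-1-yl)benzaldehyde; 8 neryl acetate
Product: 9 2,6-dihydroxy-3-(3,7-dimethylocta-1,6-dien-3-yl)-5-(3-methoxybenzoyl)-3-(3-methylbut-2-en-1-yl)-4-oxocyclohexa-1,5-diene-1-carbaldehyde (C1 and C8 as in the target)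
Conditions: Pd2(dba)3·CHCl3 (2.5 mol%), trans-N,N'-(cyclohexane-1,2-diyl)bis[2-(diphenylphosphanyl)benzamide] (7.5 mol%, whichever enantiomer gives the drawn C1 configuration), Et3N, CH2Cl2, 0 °C to rt
Reagents that add atoms: none
Why: Proposed new method: ionisation of neryl acetate by zerovalent palladium gives a 1,1-disubstituted π-allyl complex, and the enolate of 7, which is carbon-nucleophilic only at C1 because C3 and C5 carry acyl groups, should attack it outer-sphere at the substituted terminus inside the chiral pocket of the diamide bisphosphine, so that the chosen ligand antipode fixes the face of C1 and the retained Z geometry of the allyl fragment fixes C8; the closest known reaction type is the palladium-catalysed branched-selective asymmetric allylic alkylation (reverse prenylation and geranylation) of 3-substituted oxindole enolates with this ligand class, which forms vicinal quaternary centres, and the new element is its use on a dearomatising acylphloroglucinol enolate.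

Step 5
Reactants: 9 the dearomatised aldehyde of step 4; 10 prenyl acetate
Product: 11 2-hydroxy-5-(3,7-dimethylocta-1,6-dien-3-yl)-3-(3-methoxybenzoyl)-1,5-bis(3-methylbut-2-en-1-yl)-4,6-dioxocyclohex-2-ene-1-carbaldehyde (formyl cis to the octadienyl group; C1, C5 and C8 as in the target)
Conditions: Pd(PPh3)4 (5 mol%), Et3N, THF, 40 °C
Reagents that add atoms: none
Why: Tsuji–Trost allylation of a highly acidic formyl dicarbonyl carbon, in which the stabilised nucleophile attacks the unsubstituted terminus of the prenyl π-allyl complex (O-allyl products re-ionise), C5 reacts in preference to the aroyl-bearing C3 for steric reasons, and approach anti to the tertiary group at C1 (1,3 across C9) sets C5 with the formyl carbon, the future C6, cis to C8.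

Step 6
Reactants: 11 the quaternary aldehyde of step 5
Product: 12 3-hydroxy-4-(hydroxymethyl)-6-(3,7-dimethylocta-1,6-dien-3-yl)-2-(3-methoxybenzoyl)-4,6-bis(3-methylbut-2-en-1-yl)cyclohex-2-ene-1,5-dione
Conditions: NaBH(OAc)3, AcOH, THF, 0 °C
Reagents that add atoms: none
Why: Acyloxyborohydride reduction should be selective for the aldehyde over the hindered C9 ketone and the enolised triketone, and the acidic medium protonates the alkoxide at once, which suppresses retro-aldol loss of formaldehyde.

Step 7
Reactants: 12 the hydroxymethyl enol of step 6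
Product: 13 4-(hydroxymethyl)-3-methoxy-6-(3,7-dimethylocta-1,6-dien-3-yl)-2-(3-methoxybenzoyl)-4,6-bis(3-methylbut-2-en-1-yl)cyclohex-2-ene-1,5-dione
Conditions: TMSCHN2, PhMe–MeOH, 0 °C
Reagents that add atoms: (trimethylsilyl)diazomethane, C[Si](C)(C)C=[N+]=[N-]
Why: O-methylation of the acidic enol by diazomethane released in situ masks the triketone as a vinylogous ester, while the neutral primary alcohol is not methylated.

Step 8
Reactants: 13 the vinylogous ester alcohol of step 7
Product: 15 4-(iodomethyl)-3-methoxy-6-(3,7-dimethylocta-1,6-dien-3-yl)-2-(3-methoxybenzoyl)-4,6-bis(3-methylbut-2-en-1-yl)cyclohex-2-ene-1,5-dione, via triflate 14 (not isolated)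
Conditions: Tf2O, 2,6-lutidine, CH2Cl2, −78 °C; then Bu4NI, MeCN, 40 °C
Reagents that add atoms: tetrabutylammonium iodide, CCCC[N+](CCCC)(CCCC)CCCC.[I-]
Why: Sulfonylation followed by SN2 displacement, in which the very good triflate leaving group compensates for the β-quaternary (neopentyl-type) carbon and the absence of β-hydrogen atoms excludes elimination.

Step 9
Reactants: 15 the iodide of step 8
Product: 16 (1S,5S,8S)-4-methoxy-3-(3-methoxybenzoyl)-8-methyl-7-methylidene-1,5-bis(3-methylbut-2-en-1-yl)-8-(4-methylpent-3-en-1-yl)bicyclo[3.3.1]non-3-ene-2,9-dione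
Conditions: Pd(OAc)2 (10 mol%), Xantphos (20 mol%), Cs2CO3, PhH, blue LEDs, rt
Reagents that add atoms: none
Why: Photo-excited zerovalent palladium transfers an electron to the neopentyl-type C6–I bond, the C6 radical (paired with monovalent palladium iodide) adds 6-exo-trig to C7 of the vinyl group, the new C1' radical recombines with palladium, and β-hydride elimination of H7, the only β-hydrogen, releases the exocyclic C7=C1' alkene and, after loss of HI to Cs2CO3, the catalyst. The closest known reaction type is the palladium-catalysed intramolecular alkyl Heck reaction of unactivated primary alkyl iodides with pendant alkenes. Ring B is closed in the 6-exo-trig mode across the 1,3-cis (diaxial) C6 and C8 arms of ring A, which turns the monocycle into the bicyclo[3.3.1]nonane. No new stereocentre is formed: C7 becomes trigonal and C1, C5 and C8 are carried over unchanged, the bridgeheads being fixed by the cis arrangement set in steps 4 and 5. The step needs chemoselectivity for the vinyl group over the four trisubstituted alkenes and over 3-exo attack on the C9 carbonyl, and regioselective elimination; these are secured by the quaternary C5 (no β-hydrogen at C6, C6 held within bonding distance of C7), the trans disposition of C6 and the C1 prenyl group, the enol-ether state of C4, and the quaternary C8, which leaves H7 as the only hydrogen palladium can remove.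

Step 10
Reactants: 16 the 7-methylidene bicycle of step 9; 17 1-bromo-2-methylprop-1-ene
Product: 19 (1S,5S,7S,8S)-4-methoxy-3-(3-methoxybenzoyl)-8-methyl-1,5,7-tris(3-methylbut-2-en-1-yl)-8-(4-methylpent-3-en-1-yl)bicyclo[3.3.1]non-3-ene-2,9-dione, via alkylborane 18 (not isolated)
Conditions: 9-BBN dimer, THF, 0 °C to rt; then 17, Pd(dppf)Cl2 (5 mol%), Cs2CO3, DMF–H2O, 50 °C
Reagents that add atoms: none
Why: Anti-Markovnikov hydroboration by 9-BBN should be selective for the 1,1-disubstituted exocyclic alkene over the four trisubstituted alkenes and deliver H7 from the exo face of ring B (the face turned away from ring A and its aroyl group), which places C1' endo as in the target, and B-alkyl Suzuki–Miyaura coupling with the alkenyl bromide then completes the prenyl group without touching C7.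

Step 11
Reactants: 19 the doubly O-methylated target of step 10
Product: 20 (1S,5S,7S,8S)-4-hydroxy-3-(3-hydroxybenzoyl)-8-methyl-1,5,7-tris(3-methylbut-2-en-1-yl)-8-(4-methylpent-3-en-1-yl)bicyclo[3.3.1]non-3-ene-2,9-dione
Conditions: EtSNa, DMF, 120 °C; then aq HCl
Reagents that add atoms: none
Why: Nucleophilic demethylation (SN2 by thiolate at both methyl groups) cleaves the aryl methyl ether and the vinylogous methyl ester under non-acidic conditions that spare the prenyl groups, the product being protected as its enolate and phenolate until acidification.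

**Compound list**

1 | phloroglucinol (benzene-1,3,5-triol) | Oc1cc(O)cc(O)c1 | starting material
2 | 3-methoxybenzoyl chloride | COc1cccc(c1)C(Cl)=O | starting material
3 | (3-methoxyphenyl)(2,4,6-trihydroxyphenyl)methanone | COc1cccc(c1)C(=O)c1c(O)cc(O)cc1O | intermediate
4 | N-{[2,4,6-trihydroxy-3-(3-methoxybenzoyl)phenyl]methylidene}-N-methylmethanaminium chloride (not isolated) | C[N+](C)=Cc1c(O)cc(O)c(C(=O)c2cccc(OC)c2)c1O.[Cl-] | intermediate
5 | 2,4,6-trihydroxy-3-(3-methoxybenzoyl)benzaldehyde | O=Cc1c(O)cc(O)c(C(=O)c2cccc(OC)c2)c1O | intermediate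
6 | prenyl bromide (1-bromo-3-methylbut-2-ene) | CC(C)=CCBr | starting material
7 | 2,4,6-trihydroxy-3-(3-methoxybenzoyl)-5-(3-methylbut-2-en-1-yl)benzaldehyde | CC(C)=CCc1c(O)c(C=O)c(O)c(C(=O)c2cccc(OC)c2)c1O | intermediate
8 | neryl acetate [(2Z)-3,7-dimethylocta-2,6-dien-1-yl acetate] | CC(C)=CCC/C(C)=C\COC(C)=O | starting material
9 | 2,6-dihydroxy-3-(3,7-dimethylocta-1,6-dien-3-yl)-5-(3-methoxybenzoyl)-3-(3-methylbut-2-en-1-yl)-4-oxocyclohexa-1,5-diene-1-carbaldehyde (C1 and C8 as in the target) | C=C[C@](C)(CCC=C(C)C)[C@]1(CC=C(C)C)C(=O)C(C(=O)c2cccc(OC)c2)=C(O)C(C=O)=C1O | intermediate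
10 | prenyl acetate (3-methylbut-2-en-1-yl acetate) | CC(C)=CCOC(C)=O | starting material
11 | 2-hydroxy-5-(3,7-dimethylocta-1,6-dien-3-yl)-3-(3-methoxybenzoyl)-1,5-bis(3-methylbut-2-en-1-yl)-4,6-dioxocyclohex-2-ene-1-carbaldehyde (formyl cis to the octadienyl group) | C=C[C@](C)(CCC=C(C)C)[C@]1(CC=C(C)C)C(=O)C(C(=O)c2cccc(OC)c2)=C(O)[C@](CC=C(C)C)(C=O)C1=O | intermediate
12 | 3-hydroxy-4-(hydroxymethyl)-6-(3,7-dimethylocta-1,6-dien-3-yl)-2-(3-methoxybenzoyl)-4,6-bis(3-methylbut-2-en-1-yl)cyclohex-2-ene-1,5-dione | C=C[C@](C)(CCC=C(C)C)[C@]1(CC=C(C)C)C(=O)C(C(=O)c2cccc(OC)c2)=C(O)[C@](CC=C(C)C)(CO)C1=O | intermediate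
13 | 4-(hydroxymethyl)-3-methoxy-6-(3,7-dimethylocta-1,6-dien-3-yl)-2-(3-methoxybenzoyl)-4,6-bis(3-methylbut-2-en-1-yl)cyclohex-2-ene-1,5-dione | C=C[C@](C)(CCC=C(C)C)[C@]1(CC=C(C)C)C(=O)C(C(=O)c2cccc(OC)c2)=C(OC)[C@](CC=C(C)C)(CO)C1=O | intermediate
14 | trifluoromethanesulfonate of the primary alcohol 13 (not isolated) | C=C[C@](C)(CCC=C(C)C)[C@]1(CC=C(C)C)C(=O)C(C(=O)c2cccc(OC)c2)=C(OC)[C@](CC=C(C)C)(COS(=O)(=O)C(F)(F)F)C1=O | intermediate
15 | 4-(iodomethyl)-3-methoxy-6-(3,7-dimethylocta-1,6-dien-3-yl)-2-(3-methoxybenzoyl)-4,6-bis(3-methylbut-2-en-1-yl)cyclohex-2-ene-1,5-dione | C=C[C@](C)(CCC=C(C)C)[C@]1(CC=C(C)C)C(=O)C(C(=O)c2cccc(OC)c2)=C(OC)[C@](CC=C(C)C)(CI)C1=O | intermediate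
16 | (1S,5S,8S)-4-methoxy-3-(3-methoxybenzoyl)-8-methyl-7-methylidene-1,5-bis(3-methylbut-2-en-1-yl)-8-(4-methylpent-3-en-1-yl)bicyclo[3.3.1]non-3-ene-2,9-dione | CC(C)=CCC[C@@]1(C)C(=C)C[C@]2(CC=C(C)C)C(=O)[C@@]1(CC=C(C)C)C(=O)C(C(=O)c1cccc(OC)c1)=C2OC | intermediate
17 | 1-bromo-2-methylprop-1-ene | CC(C)=CBr | starting material
18 | 7-endo-[(9-borabicyclo[3.3.1]nonan-9-yl)methyl] compound from 16 (not isolated) | CC(C)=CCC[C@@]1(C)[C@@H](CB3C4CCCC3CCC4)C[C@]2(CC=C(C)C)C(=O)[C@@]1(CC=C(C)C)C(=O)C(C(=O)c1cccc(OC)c1)=C2OC | intermediate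
19 | (1S,5S,7S,8S)-4-methoxy-3-(3-methoxybenzoyl)-8-methyl-1,5,7-tris(3-methylbut-2-en-1-yl)-8-(4-methylpent-3-en-1-yl)bicyclo[3.3.1]non-3-ene-2,9-dione | CC(C)=CCC[C@@]1(C)[C@@H](CC=C(C)C)C[C@]2(CC=C(C)C)C(=O)[C@@]1(CC=C(C)C)C(=O)C(C(=O)c1cccc(OC)c1)=C2OC | intermediate
20 | (1S,5S,7S,8S)-4-hydroxy-3-(3-hydroxybenzoyl)-8-methyl-1,5,7-tris(3-methylbut-2-en-1-yl)-8-(4-methylpent-3-en-1-yl)bicyclo[3.3.1]non-3-ene-2,9-dione (CNP0406274.1) | CC(C)=CCC[C@@]1(C)[C@@H](CC=C(C)C)C[C@]2(CC=C(C)C)C(=O)[C@@]1(CC=C(C)C)C(=O)C(C(=O)c1cccc(O)c1)=C2O | target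

**Step count and risks**

Total step count: 11. Longest linear sequence: 11 steps (from phloroglucinol).

Steps most likely to fail:

Step 4 (Proposed new method). The enolate may attack the unsubstituted allyl terminus (linear transfer), stop at O-allylation, or discriminate the two faces of C1 poorly. The fallback uses known chemistry and sets out from 7. Mitsunobu etherification with nerol (PPh3, diisopropyl azodicarboxylate, THF, 0 °C) at the C9 oxygen, which lies para to the aroyl group, should give the aryl neryl ether F1; any ether on the oxygen between C1 and C3 would lead to the C8 epimer and is removed at this stage. Heating F1 (toluene, 100 °C) should bring about an aromatic Claisen rearrangement onto the prenyl-bearing ortho carbon C1. Its chair transition state necessarily bonds C1 to the tertiary allyl terminus, and with the Z alkene it should give the C1/C8 relationship of 9, as the racemate: 9 together with ent-9 F2. Resolution of this acidic triketone, by crystallisation of its (−)-quinine salt or by preparative chromatography on a chiral phase, comes back to the route at 9.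

Step 9 (key step). The C6 radical may add to the C9 carbonyl and trigger a 1,2-acyl shift (Dowd–Beckwith ring enlargement of ring A) faster than it closes onto C7, or palladium hydride may move the exocyclic alkene into ring B. The fallback avoids a C6 radical and sets out from 13. Hydroboration of the vinyl group (9-BBN, THF; then NaBO3·4H2O) should give the diol F5. Parikh–Doering oxidation (SO3·pyridine, DMSO, iPr2NEt) should give the dialdehyde F6, which is treated in the same flask with pyrrolidine and AcOH. The resulting intramolecular aldol condensation, between the non-enolisable C6 aldehyde and the C7 methylene of the second aldehyde, closes ring B at C6–C7 as the enal F7. Luche reduction (NaBH4, CeCl3·7H2O, MeOH, −78 °C) should give the allylic alcohol F8, and ClCO2Me with pyridine its methyl carbonate F9. Reduction of the π-allyl complex by formate (Pd(OAc)2, PBu3, HCO2NH4, THF), with hydride delivered to the ring terminus C6, comes back to the route at 16.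

Step 5. O-allylation of the formyl enol may fail to revert, allylation may occur at C3, or the non-enolisable product may lose its formyl group under nucleophilic conditions; approach syn to the C1 tertiary group would give the C5 epimer. The fallback sets out from 9. Copper-catalysed O-alkylation with 3-chloro-3-methylbut-1-yne (CuCl2, DBU, MeCN, 0 °C) should give the 1,1-dimethylpropargyl enol ether F3; ethers on any of the three oxygen atoms that flank C5 converge. Semi-hydrogenation (H2, Pd/CaCO3 poisoned with Pb(OAc)2, quinoline, EtOAc) should give the 1,1-dimethylallyl enol ether F4. Gentle heating (toluene, 70 °C) should effect a Claisen rearrangement that delivers the linear prenyl group to C5 on the face anti to the C1 tertiary group and restores the carbonyl, coming back to the route at 11.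

Further compounds
F1 | step 4 | aryl neryl ether: 2,4-dihydroxy-6-[(2Z)-3,7-dimethylocta-2,6-dien-1-yloxy]-3-(3-methoxybenzoyl)-5-(3-methylbut-2-en-1-yl)benzaldehyde | CC(C)=CCC/C(C)=C\COc1c(CC=C(C)C)c(O)c(C(=O)c2cccc(OC)c2)c(O)c1C=O
F2 | step 4 | ent-9 (enantiomer of 9, removed in the resolution) | C=C[C@@](C)(CCC=C(C)C)[C@@]1(CC=C(C)C)C(=O)C(C(=O)c2cccc(OC)c2)=C(O)C(C=O)=C1O
F3 | step 5 | 1,1-dimethylpropargyl enol ether of 9 (ether on the C9 oxygen) | C=C[C@](C)(CCC=C(C)C)[C@]1(CC=C(C)C)C(=O)C(C(=O)c2cccc(OC)c2)=C(O)C(C=O)=C1OC(C)(C)C#C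
F4 | step 5 | 1,1-dimethylallyl enol ether of 9 (ether on the C9 oxygen) | C=C[C@](C)(CCC=C(C)C)[C@]1(CC=C(C)C)C(=O)C(C(=O)c2cccc(OC)c2)=C(O)C(C=O)=C1OC(C)(C)C=C
F5 | step 9 | diol: 13 with the vinyl group converted into 2-hydroxyethyl | OCC[C@](C)(CCC=C(C)C)[C@]1(CC=C(C)C)C(=O)C(C(=O)c2cccc(OC)c2)=C(OC)[C@](CC=C(C)C)(CO)C1=O
F6 | step 9 | dialdehyde from F5 (not isolated) | O=CC[C@](C)(CCC=C(C)C)[C@]1(CC=C(C)C)C(=O)C(C(=O)c2cccc(OC)c2)=C(OC)[C@](CC=C(C)C)(C=O)C1=O
F7 | step 9 | bicyclic enal: (1S,5S,8S)-4-methoxy-3-(3-methoxybenzoyl)-8-methyl-1,5-bis(3-methylbut-2-en-1-yl)-8-(4-methylpent-3-en-1-yl)-2,9-dioxobicyclo[3.3.1]nona-3,6-diene-7-carbaldehyde | CC(C)=CCC[C@@]1(C)C(C=O)=C[C@]2(CC=C(C)C)C(=O)[C@@]1(CC=C(C)C)C(=O)C(C(=O)c1cccc(OC)c1)=C2OC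
F8 | step 9 | allylic alcohol: 7-(hydroxymethyl) analogue of F7 | CC(C)=CCC[C@@]1(C)C(CO)=C[C@]2(CC=C(C)C)C(=O)[C@@]1(CC=C(C)C)C(=O)C(C(=O)c1cccc(OC)c1)=C2OC
F9 | step 9 | methyl carbonate of F8 | CC(C)=CCC[C@@]1(C)C(COC(=O)OC)=C[C@]2(CC=C(C)C)C(=O)[C@@]1(CC=C(C)C)C(=O)C(C(=O)c1cccc(OC)c1)=C2OC
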